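The plan rests on building the C5–C6 oxirane (chain numbered C1 = CH2Cl to C8 = CHBr) from an E-alkene by way of a six-membered iodocarbonate anchored on the C3 oxygen. In the target the hydroxyl on C3 and the oxirane oxygen on C5 stand 1,3-syn, which is what a cis-4,6-disubstituted 1,3-dioxan-2-one through O3, C3, C4, C5 and O5 enforces. One iodocyclisation therefore relays C3 to C5 and, by anti addition, to C6; opening the carbonate then closes the trans-oxirane with inversion at C6. The precursor is the tert-butyl carbonate of (3R,5E)-2,6-dimethylhepta-1,5-dien-3-ol with a silyl ether at C7. The halogens at C7/C8 and C1/C2 come last.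

Key step: step 6

Remark: the ligand enantiomer in step 13 is assumed to be the one whose face preference for bromine delivery gives (2R); if the opposite sense were found, its mirror image would be used.

Step 1
Reactants: 1 methacrolein (2-methylprop-2-enal); 2 B-allyldiisopinocampheylborane made from (−)-α-pinene, allylbis[(1S,2R,3S,5S)-2,6,6-trimethylbicyclo[3.1.1]hept-3-yl]borane
Product: 4 (3R)-2-methylhexa-1,5-dien-3-ol, via borinate ester 3 (not isolated)
Conditions: 2 (1 M in pentane), Et2O, −78 °C; then NaOH, H2O2, 0 °C → rt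
Reagents that add atoms: none
Why: Brown allylboration through a chair Zimmerman–Traxler transition state, in which the isopinocampheyl groups from (−)-α-pinene send the allyl group to the Re face of the aldehyde and so set C3 as R before oxidative work-up frees the alcohol.

Step 2
Reactants: 4 (3R)-2-methylhexa-1,5-dien-3-ol; 5 di-tert-butyl dicarbonate
Product: 6 tert-butyl (3R)-2-methylhexa-1,5-dien-3-yl carbonate
Conditions: DMAP (cat.), MeCN, rt
Reagents that add atoms: none
Why: DMAP-catalysed acylation of the secondary alcohol by the dicarbonate should give the mixed tert-butyl carbonate without touching the stereocentre.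

Step 3
Reactants: 6 tert-butyl (3R)-2-methylhexa-1,5-dien-3-yl carbonate; 1 methacrolein (excess)
Product: 7 tert-butyl (3R,5E)-2,6-dimethyl-7-oxohepta-1,5-dien-3-yl carbonate
Conditions: second-generation Hoveyda–Grubbs catalyst (3 mol %), CH2Cl2, 40 °C
Reagents that add atoms: none
Why: Olefin cross-metathesis, in which the monosubstituted alkene exchanges with the enal while the hindered isopropenyl group stays inert, and the conjugated trisubstituted alkene should form as the thermodynamically preferred E isomer.

Step 4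
Reactants: 7 tert-butyl (3R,5E)-2,6-dimethyl-7-oxohepta-1,5-dien-3-yl carbonate
Product: 8 tert-butyl (3R,5E)-7-hydroxy-2,6-dimethylhepta-1,5-dien-3-yl carbonate
Conditions: NaBH4, CeCl3·7H2O, MeOH, −40 °C
Reagents that add atoms: none
Why: Luche reduction should deliver hydride 1,2 to the enal and leave the carbonate and both alkenes untouched.

Step 5
Reactants: 8 tert-butyl (3R,5E)-7-hydroxy-2,6-dimethylhepta-1,5-dien-3-yl carbonate
Product: 9 tert-butyl (3R,5E)-7-[(tert-butyldiphenylsilyl)oxy]-2,6-dimethylhepta-1,5-dien-3-yl carbonate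
Conditions: TBDPSCl, imidazole, CH2Cl2, 0 °C → rt
Reagents that add atoms: tert-butyl(chloro)diphenylsilane, CC(C)(C)[Si](Cl)(c1ccccc1)c1ccccc1
Why: Silylation of the primary allylic alcohol gives a bulky, non-participating, base-stable ether, which keeps the C7 oxygen from attacking C6 in steps 6 and 7.

Step 6
Reactants: 9 tert-butyl (3R,5E)-7-[(tert-butyldiphenylsilyl)oxy]-2,6-dimethylhepta-1,5-dien-3-yl carbonate
Product: 10 (4R,6S)-6-[(2R)-1-[(tert-butyldiphenylsilyl)oxy]-2-iodopropan-2-yl]-4-(prop-1-en-2-yl)-1,3-dioxan-2-one (cis ring)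
Conditions: IBr, PhMe, −85 °C; then aq. Na2S2O3/NaHCO3; used at once in step 7
Reagents that add atoms: iodine monobromide, IBr
Why: IBr forms an iodonium ion on the electron-rich trisubstituted C5=C6 alkene, the carbonyl oxygen of the carbonate opens it at C5 anti to iodine, and the cationic ring then gives up its tert-butyl group to bromide. This is the established iodocarbonate cyclisation of homoallylic tert-butyl carbonates, applied here to a trisubstituted alkene. The 1,3-dioxan-2-one ring closes by 6-exo-trig attack of oxygen on C5. C5 is controlled by the C3 stereocentre through a chair-like transition state with the isopropenyl group and the C5 side chain both equatorial, which gives the cis ring, and C6 is controlled by the E geometry of the alkene because the addition is stereospecifically anti. The step needs attack at C5 and not 7-endo attack at the tertiary C6, which the six-membered ring and the electron-withdrawing silyloxymethyl group on C6 should secure. It also needs the isopropenyl alkene to stay untouched, which its lower substitution, the deactivating allylic carbonate oxygen and the slower five-membered closure should secure at −85 °C.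

Step 7
Reactants: 10 (4R,6S)-6-[(2R)-1-[(tert-butyldiphenylsilyl)oxy]-2-iodopropan-2-yl]-4-(prop-1-en-2-yl)-1,3-dioxan-2-one
Product: 12 (2R)-1-[(2S,3S)-3-{[(tert-butyldiphenylsilyl)oxy]methyl}-3-methyloxiran-2-yl]-3-methylbut-3-en-2-ol, via iodo diol 11 (not isolated)
Conditions: K2CO3, MeOH, 0 °C → rt
Reagents that add atoms: none
Why: Methanolysis of the cyclic carbonate frees the C5 alkoxide, which displaces the neighbouring tertiary iodide by intramolecular SN2 (3-exo-tet) with inversion at C6, so oxygen ends up added syn to the former E-alkene and the trans-oxirane results with C3 and C5 unchanged.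

Step 8
Reactants: 12 (2R)-1-[(2S,3S)-3-{[(tert-butyldiphenylsilyl)oxy]methyl}-3-methyloxiran-2-yl]-3-methylbut-3-en-2-ol
Product: 13 (2R)-1-[(2S,3S)-3-(hydroxymethyl)-3-methyloxiran-2-yl]-3-methylbut-3-en-2-ol
Conditions: TBAF, THF, 0 °C
Reagents that add atoms: none
Why: Fluoride cleaves the Si–O bond (silyl ether deprotection) while the oxirane, the alkene and the secondary alcohol are left alone.

Step 9
Reactants: 13 (2R)-1-[(2S,3S)-3-(hydroxymethyl)-3-methyloxiran-2-yl]-3-methylbut-3-en-2-ol
Product: 14 (2R,3S)-3-[(2R)-2-hydroxy-3-methylbut-3-en-1-yl]-2-methyloxirane-2-carbaldehyde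
Conditions: TEMPO (cat.), PhI(OAc)2, CH2Cl2, 0 °C → rt
Reagents that add atoms: none
Why: Oxoammonium (TEMPO) oxidation is selective for the primary alcohol over the secondary C3 carbinol, and the trans ring fusion that a lactol would need rules out over-oxidation.

Step 10
Reactants: 14 (2R,3S)-3-[(2R)-2-hydroxy-3-methylbut-3-en-1-yl]-2-methyloxirane-2-carbaldehyde; 15 dimethyl (1-diazo-2-oxopropyl)phosphonate (Bestmann–Ohira reagent)
Product: 16 (2R)-1-[(2S,3S)-3-ethynyl-3-methyloxiran-2-yl]-3-methylbut-3-en-2-ol
Conditions: K2CO3, MeOH, 0 °C → rt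
Reagents that add atoms: none
Why: Ohira–Bestmann (Seyferth–Gilbert) homologation, in which the diazophosphonate anion generated in methanol adds to the non-enolisable aldehyde and the derived alkylidene carbene rearranges to the terminal alkyne, with the quaternary C6 unable to epimerise.

Step 11
Reactants: 16 (2R)-1-[(2S,3S)-3-ethynyl-3-methyloxiran-2-yl]-3-methylbut-3-en-2-ol
Product: 17 (2R)-1-[(2S,3S)-3-(bromoethynyl)-3-methyloxiran-2-yl]-3-methylbut-3-en-2-ol
Conditions: NBS, AgNO3 (cat.), acetone, rt, dark
Reagents that add atoms: N-bromosuccinimide, O=C1CCC(=O)N1Br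
Why: Silver-catalysed electrophilic bromination of the terminal alkyne C–H through the silver acetylide should be much faster than attack of NBS on the alkene.

Step 12
Reactants: 17 (2R)-1-[(2S,3S)-3-(bromoethynyl)-3-methyloxiran-2-yl]-3-methylbut-3-en-2-ol
Product: 18 (2R)-1-{(2S,3R)-3-[(Z)-2-bromo-1-chloroethenyl]-3-methyloxiran-2-yl}-3-methylbut-3-en-2-ol
Conditions: LiCl, Pd(OAc)2 (5 mol %), 1,5-cyclooctadiene (10 mol %), AcOH–CH2Cl2 (1:4), 0 °C → rt
Reagents that add atoms: lithium chloride, [Li+].[Cl-]
Why: Palladium-catalysed anti-hydrochlorination of a 1-bromoalkyne, in which chloride adds to C7 trans to divalent palladium on C8 and protonolysis of the vinylpalladium bond places H and Cl anti, which gives the Z alkene with Cl and Br on the same side.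

Step 13
Reactants: 18 (2R)-1-{(2S,3R)-3-[(Z)-2-bromo-1-chloroethenyl]-3-methyloxiran-2-yl}-3-methylbut-3-en-2-ol
Product: 19 (2R,3R)-3-bromo-1-{(2S,3R)-3-[(Z)-2-bromo-1-chloroethenyl]-3-methyloxiran-2-yl}-4-chloro-3-methylbutan-2-ol (target)
Conditions: NBS, ClTi(OiPr)3, matched enantiomer of a tridentate salicylaldimine amino-alcohol (Schiff-base) ligand (20 mol %), hexanes, −20 °C
Reagents that add atoms: N-bromosuccinimide, O=C1CCC(=O)N1Br; chlorotitanium triisopropoxide, CC(C)O[Ti](Cl)(OC(C)C)OC(C)C
Why: Titanium-alkoxide-directed bromochlorination of an allylic alcohol, in which the C3 alkoxide binds the chiral chlorotitanium complex, NBS forms the bromonium ion on the ligand-selected face of C1=C2 and chloride passes from titanium to the distal C1 anti to bromine, which leaves the tertiary bromide on C2 as R and overrides Markovnikov opening.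

Compound list
1 | methacrolein (2-methylprop-2-enal) | C=C(C)C=O | starting material
2 | B-allyldiisopinocampheylborane from (−)-α-pinene, allylbis[(1S,2R,3S,5S)-2,6,6-trimethylbicyclo[3.1.1]hept-3-yl]borane | C=CCB([C@H]1C[C@H]2C[C@@H]([C@@H]1C)C2(C)C)[C@H]1C[C@H]2C[C@@H]([C@@H]1C)C2(C)C | starting material
3 | (3R)-2-methylhexa-1,5-dien-3-yl diisopinocampheylborinate | C=C(C)[C@H](OB([C@H]1C[C@H]2C[C@@H]([C@@H]1C)C2(C)C)[C@H]1C[C@H]2C[C@@H]([C@@H]1C)C2(C)C)CC=C | intermediate (not isolated)
4 | (3R)-2-methylhexa-1,5-dien-3-ol | C=C(C)[C@H](O)CC=C | intermediate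
5 | di-tert-butyl dicarbonate | CC(C)(C)OC(=O)OC(=O)OC(C)(C)C | starting material
6 | tert-butyl (3R)-2-methylhexa-1,5-dien-3-yl carbonate | C=C(C)[C@H](OC(=O)OC(C)(C)C)CC=C | intermediate
7 | tert-butyl (3R,5E)-2,6-dimethyl-7-oxohepta-1,5-dien-3-yl carbonate | C=C(C)[C@H](OC(=O)OC(C)(C)C)C/C=C(\C)C=O | intermediate
8 | tert-butyl (3R,5E)-7-hydroxy-2,6-dimethylhepta-1,5-dien-3-yl carbonate | C=C(C)[C@H](OC(=O)OC(C)(C)C)C/C=C(\C)CO | intermediate
9 | tert-butyl (3R,5E)-7-[(tert-butyldiphenylsilyl)oxy]-2,6-dimethylhepta-1,5-dien-3-yl carbonate | C=C(C)[C@H](OC(=O)OC(C)(C)C)C/C=C(\C)CO[Si](C(C)(C)C)(c1ccccc1)c1ccccc1 | intermediate (key-step precursor)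
10 | (4R,6S)-6-[(2R)-1-[(tert-butyldiphenylsilyl)oxy]-2-iodopropan-2-yl]-4-(prop-1-en-2-yl)-1,3-dioxan-2-one | C=C(C)[C@H]1C[C@H](OC(=O)O1)[C@](C)(I)CO[Si](C(C)(C)C)(c1ccccc1)c1ccccc1 | intermediate (key-step product)
11 | (3R,5S,6R)-7-[(tert-butyldiphenylsilyl)oxy]-6-iodo-2,6-dimethylhept-1-ene-3,5-diol | C=C(C)[C@H](O)C[C@H](O)[C@](C)(I)CO[Si](C(C)(C)C)(c1ccccc1)c1ccccc1 | intermediate (not isolated)
12 | (2R)-1-[(2S,3S)-3-{[(tert-butyldiphenylsilyl)oxy]methyl}-3-methyloxiran-2-yl]-3-methylbut-3-en-2-ol | C=C(C)[C@H](O)C[C@@H]1O[C@@]1(C)CO[Si](C(C)(C)C)(c2ccccc2)c2ccccc2 | intermediate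
13 | (2R)-1-[(2S,3S)-3-(hydroxymethyl)-3-methyloxiran-2-yl]-3-methylbut-3-en-2-ol | C=C(C)[C@H](O)C[C@@H]1O[C@@]1(C)CO | intermediate
14 | (2R,3S)-3-[(2R)-2-hydroxy-3-methylbut-3-en-1-yl]-2-methyloxirane-2-carbaldehyde | C=C(C)[C@H](O)C[C@@H]1O[C@@]1(C)C=O | intermediate
15 | dimethyl (1-diazo-2-oxopropyl)phosphonate | CC(=O)C(=[N+]=[N-])P(=O)(OC)OC | starting material
16 | (2R)-1-[(2S,3S)-3-ethynyl-3-methyloxiran-2-yl]-3-methylbut-3-en-2-ol | C=C(C)[C@H](O)C[C@@H]1O[C@@]1(C)C#C | intermediate
17 | (2R)-1-[(2S,3S)-3-(bromoethynyl)-3-methyloxiran-2-yl]-3-methylbut-3-en-2-ol | C=C(C)[C@H](O)C[C@@H]1O[C@@]1(C)C#CBr | intermediate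
18 | (2R)-1-{(2S,3R)-3-[(Z)-2-bromo-1-chloroethenyl]-3-methyloxiran-2-yl}-3-methylbut-3-en-2-ol | C=C(C)[C@H](O)C[C@@H]1O[C@@]1(C)/C(Cl)=C/Br | intermediate
19 | (2R,3R)-3-bromo-1-{(2S,3R)-3-[(Z)-2-bromo-1-chloroethenyl]-3-methyloxiran-2-yl}-4-chloro-3-methylbutan-2-ol | C[C@](Br)(CCl)[C@H](O)C[C@@H]1O[C@@]1(C)/C(Cl)=C/Br | target

Total step count: 13. Longest linear sequence: 13 steps (1 to 19).

Steps most likely to fail

Step 6. The iodonium ion may form on the isopropenyl alkene and close a five-membered carbonate, or be captured at C6 in a 7-endo mode. The chair preference may also be too weak for a clean cis ring, or the tertiary iodide may eliminate before step 7. The fallback delivers the oxygen under reagent control instead of through the tether. It sets out from 4: cross-metathesis with methacrolein (second-generation Hoveyda–Grubbs catalyst, CH2Cl2, 40 °C) should give (2E,5R)-5-hydroxy-2,6-dimethylhepta-2,6-dienal F1, and Luche reduction (NaBH4, CeCl3·7H2O, MeOH) should give (2E,5R)-2,6-dimethylhepta-2,6-diene-1,5-diol F2. Sharpless asymmetric epoxidation (L-(+)-diisopropyl tartrate, Ti(OiPr)4, tert-butyl hydroperoxide, 4 Å sieves, CH2Cl2, −20 °C) should then epoxidise only the primary E-allylic alcohol, because for this tartrate the (R)-carbinol at C3 is the slow-reacting partner of a kinetic resolution. The fallback comes back to the route at 13.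

Step 12. Opening of the oxirane by chloride in the acidic medium may compete with hydrochlorination of the bromoalkyne. The fallback accepts the opening and repairs it. It sets out from 17: the hydrochlorination is run in neat acetic acid with excess LiCl and Pd(OAc)2 until the oxirane has also been opened at the less substituted C5 with inversion, which should give (3R,5R,6R,7Z)-8-bromo-5,7-dichloro-2,6-dimethylocta-1,7-diene-3,6-diol F3. K2CO3 in methanol then lets the C6 alkoxide displace the C5 chloride with a second inversion, which restores the original oxirane. The fallback comes back to the route at 18.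

Step 13. Chloride may open the bromonium ion at the tertiary C2 (Markovnikov capture), bromine may be delivered to the wrong face, or the oxirane may be opened by the Lewis acid or captured by the bromonium ion. The fallback introduces the two halogens in separate steps and forms the C2–Br bond from bromide as nucleophile. It sets out from 18: SOCl2 in Et2O should transpose the allylic alcohol (SNi′) to (2S,3R)-3-[(Z)-2-bromo-1-chloroethenyl]-2-[(2E)-4-chloro-3-methylbut-2-en-1-yl]-3-methyloxirane F4. Shi epoxidation (D-fructose-derived ketone, KHSO5, K2CO3 buffer, MeCN–H2O, 0 °C) should give (2S,3R)-3-{[(2S,3R)-3-[(Z)-2-bromo-1-chloroethenyl]-3-methyloxiran-2-yl]methyl}-2-(chloromethyl)-2-methyloxirane F5. MgBr2·OEt2 in Et2O at −20 °C should open the new oxirane at its tertiary carbon with inversion, which gives the bromohydrin directly. The fallback comes back to the route at 19. Its own weak points are the E selectivity of the transposition and the choice between the two oxiranes in the opening.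

Further compounds
F1 | step 6 | (2E,5R)-5-hydroxy-2,6-dimethylhepta-2,6-dienal | C=C(C)[C@H](O)C/C=C(\C)C=O
F2 | step 6 | (2E,5R)-2,6-dimethylhepta-2,6-diene-1,5-diol | C=C(C)[C@H](O)C/C=C(\C)CO
F3 | step 12 | (3R,5R,6R,7Z)-8-bromo-5,7-dichloro-2,6-dimethylocta-1,7-diene-3,6-diol | C=C(C)[C@H](O)C[C@@H](Cl)[C@](O)(C)/C(Cl)=C/Br
F4 | step 13 | (2S,3R)-3-[(Z)-2-bromo-1-chloroethenyl]-2-[(2E)-4-chloro-3-methylbut-2-en-1-yl]-3-methyloxirane | ClC/C(C)=C/C[C@@H]1O[C@@]1(C)/C(Cl)=C/Br
F5 | step 13 | (2S,3R)-3-{[(2S,3R)-3-[(Z)-2-bromo-1-chloroethenyl]-3-methyloxiran-2-yl]methyl}-2-(chloromethyl)-2-methyloxirane | ClC[C@@]1(C)O[C@@H]1C[C@@H]1O[C@@]1(C)/C(Cl)=C/Br
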